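The constants used here were chosen freely, and the outcome is calculated.

The catalyst leaves every step as it entered, so its 100 µM stays fixed and each step, in each direction, acts as a first-order decay with its own time constant (pseudo-first-order). With the catalyst held at that amount the flask is a linear network, so I reckon the share of target from the age of the material and leave the size of the charge out.

all flasks: catalyst 100 µM
- noon: substrate 20 mM; a single well-mixed tank run continuously and read at steady state, 60.0 min in it on average
- autumn: substrate 20 mM; a closed flask charged with all of it at once and left for 12 min; time 12 min
- dusk: substrate 20 mM; one stirred flow tank at steady state, fed with the mixture as stated, mean residence time 12 min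
- dawn: substrate 20 mM (fed, over 12.0 min); all but substrate at the start; substrate goes in evenly over 12.0 min, the run ends at 12 min; time 12 min

1. the set-up with the highest share of target in all that became target or isomer of the product, at the outlet or at the end ("none" if the first two lie within 2 percentage points) (noon / autumn / dusk / dawn / none)
2. share of target in all that became target or isomer of the product, at the outlet or at the end, noon
3. share of target in all that became target or isomer of the product, at the outlet or at the end, autumn
4. share of target in all that became target or isomer of the product, at the outlet or at the end, dusk
5. share of target in all that became target or isomer of the product, at the outlet or at the end, dawn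

    substrate + catalyst ⇌ target + catalyst, rate k1*[substrate]*[catalyst] forward; the back reaction follows from the equilibrium constant (K1 = 0.50, k1 = 1200 /M/min)
    target + catalyst ⇌ isomer of the product + catalyst, rate k2*[catalyst]*[target] forward; the back reaction follows from the equilibrium constant (K2 = 3.1, k2 = 1700 /M/min)
    isomer of the product + catalyst ⇌ substrate + catalyst, rate k3*[catalyst]*[isomer of the product] forward; the back reaction follows from the equilibrium constant (k3 = 190 /M/min)

- the stated concentrations are those of everything mixed, before any reaction; amounts are the same in each set-up
- the feed brings no volume worth counting
- run time (autumn): 12 min

My decision for the next run is whether to charge the substrate at once or dose it. Substrate goes to target at a = 0.120 /min and straight to isomer, by the reverse of the closing step, at b = 0.0294 /min, so material is born with a target share B = a/(a+b) = 80.3%. Isomer returns to target at c = 0.0548 /min and to substrate at d = 0.0190 /min, and at great age the share tends to F = 24.4%, set by the equilibrium constant of the middle step. Solving the steady balances of a tank of mean age θ gives the share S: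

S(θ) = (B + F·θ/T) / (1 + θ/T)

T = F/(c + d·B) = 3.48 min

I call T the memory time, the mean age at which a tank's share stands midway between B and F. I now replace each flask's curve of ages by its mean: 60.0 min for noon, 12 min for dusk and autumn, and for dawn, dosed evenly, 6.00 min, which is younger than autumn.

noon: 27.5%

dusk: 37.0%

autumn: 37.0%

dawn: 44.9%

The mean costs something: autumn's material has no tank-like spread of ages and dawn's spread is narrower than a tank's, and since S falls with age from B towards F, steeply at first, I expect both figures to read high, autumn's most. Even so, dawn leads, so I dose.

The forecast also names dawn, with 44.4% there, 36.9% for dusk, 32.9% for autumn and 27.4% for noon, on the ground that “younger material holds more target”. It parts from my reckoning on autumn, which it sets below dusk where I have a tie.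

The simulation gives dawn as best at 44.4%, with 37.0% for dusk, 32.9% for autumn and 27.5% for noon, so autumn reads 4 percentage points below dusk. In the autumn flask, the half-life of isomer by its forward way to substrate alone, 36 min, is longer than the run of 12 min, and it equals 10.5 memory times. The dawn flask, left to 120 min, or 34.5 memory times, reads 24.4%, level with F.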